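(The data stem from a simulated flask for an exercise; scatter was added.)

Two questions are asked of Saturday's flask, and I bracket both with a ledger and a loss constant.

common to all: free monomer 1.4 M
- Saturday's: initiator 1 mol%; the very flask that is asked about, followed so far
- Thursday's: initiator 0.67 mol%; run made earlier
- flask: initiator 1 mol%; time 2.0 d

- Saturday's (time / h: monomer in chains / %, idle adduct / %, free monomer / %): 2.00: 5.4, 2.3, 94.0; 5.00: 12.3, 5.3, 84.1; 10.0: 21.3, 8.0, 74.3; 15.0: 27.2, 10.3, 65.6
- Thursday's (time / h: monomer in chains / %, idle adduct / %, free monomer / %): 2.50: 5.4, 3.3, 93.2; 6.00: 12.2, 5.1, 84.5; 15.0: 23.4, 9.6, 69.9; 30.0: 31.0, 10.7, 56.6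

(each reading ± 0.5 percentage points)

- a species is counted by the free monomer in it: one idle adduct counts as two
- amounts and yields of monomer in chains count idle adduct too
- on the list of suspects stand: initiator -> 2 initiating radical; free monomer + initiating radical -> growing radical + monomer in chains; free monomer + growing radical -> monomer in chains + growing radical; 2 growing radical -> dead chain; free monomer + monomer in chains <-> idle adduct; monomer in chains -> over-reaction product
- in an amount of monomer in chains, one idle adduct counts as one monomer in chains

* how much monomer in chains the flask holds at 2.0 d, in percent of the free monomer charged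
* how much idle adduct the flask holds at 2.0 d, in percent of the free monomer charged

1. I book monomer as free, in chains, in idle adduct (a resting state of the chains) or in over-reaction product, so I enter the shortfall of Thursday's last reading, 7.05 %, as over-reaction product. Dividing it by the time-area of unbound monomer in chains (the reading less half the adduct reading) gives the loss constant 0.0145 /h.

2. Over the first 15.0 h, ln[free monomer] falls 1.18 times as far in Saturday's flask as in Thursday's. Thursday's later stretch runs slower than its first, so I scale that later rate for Saturday's flask, to 0.0166 /h. Run on to 2.0 d at that rate, my reckoning leaves an estimated floor of 38.0 %; stopped at 30.0 h, an estimated ceiling of 51.2 %.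

3. I close the ledger from Saturday's last reading, with the adduct reading at Thursday's 10.7 %. The floor, with unbound monomer in chains rising in a straight line, gives an upper end of 40.9 % for monomer in chains. The ceiling, with it held at its end value, gives a lower end of 29.8 %.

4. Thursday's last quotient of the adduct reading over [unbound monomer in chains][free monomer], each as a fraction of the charge, is 0.737, and with my two ends it gives an adduct estimate from 9.21 % to 9.94 %.

The forecast, 38 % and 9.5 %, reasons that “radicals are initiator-limited and fade”, and both numbers lie inside my brackets.

The flask gives 36.6 % and 9.52 %, with free monomer at 42.7 %.

    initiator → 2 initiating radical (k = 1.50 × 10⁻⁵ /s)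
    free monomer + initiating radical → growing radical + monomer in chains (k = 1300 /M/s)
    free monomer + growing radical → monomer in chains + growing radical, rate k3*[growing radical]*[free monomer] (k = 110 /M/s)
    2 growing radical → dead chain (k = 4.00 × 10⁷ /M/s)
    free monomer + monomer in chains ⇌ idle adduct, settled at all times (K = 0.250 /M)
    monomer in chains → over-reaction product (k = 3.80 × 10⁻⁶ /s)

The loss constant, carried from 1.00 d with the mean unbound monomer in chains, gives 16.1 % of over-reaction product at 2.0 d; the flask holds 15.9 %.

Left until 3.0 d, the same flask gets from it, with unbound monomer in chains held at its 2.0 d value, 27.0 %. The computed flask holds 25.9 %, with 32.3 % of monomer in chains.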